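**Retrosynthetic overview**
1. Target 14 ⇐ 12 by one global deprotection; the C3 carbinol comes from 1,3-syn reduction of β-hydroxy ketone 10 (C5–OH directs, C2–OCb reinforces).
2. Key disconnection C2–C3: C2 is used as a configurationally defined α-oxygenated carbanion (lithiated O-alkyl carbamate 9, C2 set by (+)-sparteine) and C3 as the acyl carbon of β-lactone 4; acyl–O opening gives 10 directly.
3. 4 ⇐ aldehyde 3 + ketene (catalytic asymmetric [2+2], sets C5); 3 ⇐ methyl dihydroferulate 1; carbamate 8 ⇐ tyrosol 5.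
4. Rings: none is built in the target; the only ring made is the temporary oxetan-2-one (step 3), opened again in step 6.

Assumption: the target is the all-syn (2S,3S,5S)-triol encoded by the SMILES, and (+)-sparteine and the Nelson triamine ligand are bought as reagents.

Step 1
Reactants: 1 methyl 3-(4-hydroxy-3-methoxyphenyl)propanoate
Product: 2 methyl 3-[4-(tert-butyldimethylsilyloxy)-3-methoxyphenyl]propanoate
Conditions: TBSCl (1.2 equiv), imidazole (2.5 equiv), DMF, rt
Reagents that add atoms: tert-butyldimethylsilyl chloride, CC(C)(C)[Si](C)(C)Cl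
Why: Phenol O-silylation (Corey TBSCl–imidazole protocol) masks the acidic ArOH before the hydride, Lewis-acid and organolithium steps; no stereocentre is involved.

Step 2
Reactants: 2 methyl 3-[4-(tert-butyldimethylsilyloxy)-3-methoxyphenyl]propanoate
Product: 3 3-[4-(tert-butyldimethylsilyloxy)-3-methoxyphenyl]propanal
Conditions: DIBAL-H (1.05 equiv), CH2Cl2, −78 °C; aq. Rochelle salt
Reagents that add atoms: none
Why: DIBAL-H partial reduction of the ester stops at the aldehyde because the tetrahedral aluminium hemiacetal is stable at −78 °C and collapses only on work-up.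

Step 3
Reactants: 3 3-[4-(tert-butyldimethylsilyloxy)-3-methoxyphenyl]propanal
Product: 4 (S)-4-{2-[4-(tert-butyldimethylsilyloxy)-3-methoxyphenyl]ethyl}oxetan-2-one
Conditions: AcBr (1.9 equiv), iPr2NEt (1.7 equiv), Nelson (S,S)-valinol-derived bis(triflamide) triamine–Al(III) catalyst (10 mol %), CH2Cl2, −50 °C
Reagents that add atoms: acetyl bromide, CC(=O)Br
Why: Nelson catalytic asymmetric acyl halide–aldehyde cyclocondensation, in which ketene made in situ adds [2+2] to the Al-bound aldehyde and the chiral ligand shields one aldehyde face so that C5 is set as (S) (the catalyst enantiomer that gives (4S)-4-(2-phenylethyl)oxetan-2-one from 3-phenylpropanal).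

Step 4
Reactants: 5 4-(2-hydroxyethyl)phenol (tyrosol)
Product: 7 2-[4-(tert-butyldimethylsilyloxy)phenyl]ethanol, via sodium 4-(2-hydroxyethyl)phenolate 6 (not isolated)
Conditions: NaH (1.0 equiv), THF, 0 °C; then TBSCl (1.0 equiv), 0 °C → rt
Reagents that add atoms: tert-butyldimethylsilyl chloride, CC(C)(C)[Si](C)(C)Cl
Why: Chemoselective O-silylation, since one equivalent of NaH deprotonates only the phenol (pKa ≈ 10 against ≈ 16 for the primary alcohol) and the phenolate is trapped by TBSCl.

Step 5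
Reactants: 7 2-[4-(tert-butyldimethylsilyloxy)phenyl]ethanol
Product: 8 2-[4-(tert-butyldimethylsilyloxy)phenyl]ethyl N,N-diisopropylcarbamate
Conditions: iPr2NCOCl (1.3 equiv), Et3N (1.5 equiv), CH2Cl2, reflux, 24 h
Reagents that add atoms: N,N-diisopropylcarbamoyl chloride, CC(C)N(C(C)C)C(=O)Cl
Why: O-Carbamoylation of the primary alcohol gives the Hoppe carbamate whose C=O directs and stabilises the later α-lithiation; no stereocentre is involved.

Step 6
Reactants: 8 2-[4-(tert-butyldimethylsilyloxy)phenyl]ethyl N,N-diisopropylcarbamate; 4 (S)-4-{2-[4-(tert-butyldimethylsilyloxy)-3-methoxyphenyl]ethyl}oxetan-2-one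
Product: 10 (2S,5S)-1-[4-(tert-butyldimethylsilyloxy)phenyl]-7-[4-(tert-butyldimethylsilyloxy)-3-methoxyphenyl]-5-hydroxy-3-oxoheptan-2-yl N,N-diisopropylcarbamate, via (R)-α-lithio carbamate 9 (not isolated)
Conditions: 8 (1.05 equiv), s-BuLi (1.0 equiv), (+)-sparteine (1.05 equiv), Et2O, −78 °C, 5 h; cannulate slowly into 4 (1.1 equiv), Et2O, −78 °C, 1 h; AcOH, −78 °C
Reagents that add atoms: none
Why: Proposed new method: s-BuLi/(+)-sparteine removes the pro-R α-proton of the O-alkyl carbamate (enantioselective Hoppe deprotonation, mirror image of the (−)-sparteine/pro-S case) to give the configurationally stable chelated α-oxy carbanion 9, a polarity-reversed carbinol-carbon nucleophile that attacks the strained lactone C=O with retention and opens it by acyl–O cleavage to the C5 lithium alkoxide, so C2 is set as (S) in the C2–C3 bond-forming event and C5 is carried over unchanged, while inverse addition to excess lactone at −78 °C limits over-addition and proton transfer from the product; the closest known reaction types are the retentive acylation of sparteine-complexed lithiated carbamates by CO2, chloroformates and acid chlorides and the acyl C–O opening of β-lactones by hard lithium carbanions (e.g. lithiated phosphonates) to β-hydroxy ketones.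

Step 7
Reactants: 10 (2S,5S)-1-[4-(tert-butyldimethylsilyloxy)phenyl]-7-[4-(tert-butyldimethylsilyloxy)-3-methoxyphenyl]-5-hydroxy-3-oxoheptan-2-yl N,N-diisopropylcarbamate
Product: 12 (2S,3S,5S)-1-[4-(tert-butyldimethylsilyloxy)phenyl]-7-[4-(tert-butyldimethylsilyloxy)-3-methoxyphenyl]-3,5-dihydroxyheptan-2-yl N,N-diisopropylcarbamate, via diethylboron chelate 11 (not isolated)
Conditions: Et2BOMe (1.1 equiv), THF/MeOH 4:1, −78 °C; NaBH4 (1.2 equiv), −78 °C; AcOH; MeOH co-evaporation
Reagents that add atoms: none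
Why: Narasaka–Prasad 1,3-syn reduction, in which the C5 diethylborinate chelates the C3 ketone in a half-chair and external hydride adds axially to give the 3,5-syn alcohol (C3 = S), a sense reinforced by Felkin–Anh control from C2 (C–OCb bond antiperiplanar to the incoming hydride gives 2,3-syn).

Step 8
Reactants: 12 (2S,3S,5S)-1-[4-(tert-butyldimethylsilyloxy)phenyl]-7-[4-(tert-butyldimethylsilyloxy)-3-methoxyphenyl]-3,5-dihydroxyheptan-2-yl N,N-diisopropylcarbamate
Product: 14 (2S,3S,5S)-1-(4-hydroxyphenyl)-7-(4-hydroxy-3-methoxyphenyl)heptane-2,3,5-triol, via bis(silyl ether) triol 13 (not isolated)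
Conditions: LiAlH4 (6 equiv), THF, reflux; then H2O, 2 M NaOH, MeOH, rt; NH4Cl
Reagents that add atoms: none
Why: Reductive cleavage of the hindered carbamate by LiAlH4 (hydride addition to the C=O, then loss of the C2 alkoxide) followed by hydroxide-mediated hydrolysis of the two aryl silyl ethers in the basic work-up; no C–O bond at a stereocentre is broken, so (2S,3S,5S) is retained.

**Compound list**
1 | methyl 3-(4-hydroxy-3-methoxyphenyl)propanoate (methyl dihydroferulate) | COC(=O)CCc1ccc(O)c(OC)c1 | starting material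
2 | methyl 3-[4-(tert-butyldimethylsilyloxy)-3-methoxyphenyl]propanoate | COC(=O)CCc1ccc(O[Si](C)(C)C(C)(C)C)c(OC)c1 | intermediate
3 | 3-[4-(tert-butyldimethylsilyloxy)-3-methoxyphenyl]propanal | O=CCCc1ccc(O[Si](C)(C)C(C)(C)C)c(OC)c1 | intermediate
4 | (S)-4-{2-[4-(tert-butyldimethylsilyloxy)-3-methoxyphenyl]ethyl}oxetan-2-one | O=C1C[C@H](CCc2ccc(O[Si](C)(C)C(C)(C)C)c(OC)c2)O1 | intermediate
5 | 4-(2-hydroxyethyl)phenol (tyrosol) | OCCc1ccc(O)cc1 | starting material
6 | sodium 4-(2-hydroxyethyl)phenolate (formed in the flask) | [Na+].[O-]c1ccc(CCO)cc1 | intermediate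
7 | 2-[4-(tert-butyldimethylsilyloxy)phenyl]ethanol | OCCc1ccc(O[Si](C)(C)C(C)(C)C)cc1 | intermediate
8 | 2-[4-(tert-butyldimethylsilyloxy)phenyl]ethyl N,N-diisopropylcarbamate | CC(C)N(C(C)C)C(=O)OCCc1ccc(O[Si](C)(C)C(C)(C)C)cc1 | intermediate
9 | (R)-1-lithio-2-[4-(tert-butyldimethylsilyloxy)phenyl]ethyl N,N-diisopropylcarbamate, (+)-sparteine complex (ligand not drawn; formed in the flask) | [Li][C@@H](OC(=O)N(C(C)C)C(C)C)Cc1ccc(O[Si](C)(C)C(C)(C)C)cc1 | intermediate
10 | (2S,5S)-1-[4-(tert-butyldimethylsilyloxy)phenyl]-7-[4-(tert-butyldimethylsilyloxy)-3-methoxyphenyl]-5-hydroxy-3-oxoheptan-2-yl N,N-diisopropylcarbamate | COc1cc(CC[C@H](O)CC(=O)[C@@H](OC(=O)N(C(C)C)C(C)C)Cc2ccc(O[Si](C)(C)C(C)(C)C)cc2)ccc1O[Si](C)(C)C(C)(C)C | intermediate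
11 | (2S,5S)-1-[4-(tert-butyldimethylsilyloxy)phenyl]-7-[4-(tert-butyldimethylsilyloxy)-3-methoxyphenyl]-5-(diethylboryloxy)-3-oxoheptan-2-yl N,N-diisopropylcarbamate (B–O=C chelate; formed in the flask) | COc1cc(CC[C@H](OB(CC)CC)CC(=O)[C@@H](OC(=O)N(C(C)C)C(C)C)Cc2ccc(O[Si](C)(C)C(C)(C)C)cc2)ccc1O[Si](C)(C)C(C)(C)C | intermediate
12 | (2S,3S,5S)-1-[4-(tert-butyldimethylsilyloxy)phenyl]-7-[4-(tert-butyldimethylsilyloxy)-3-methoxyphenyl]-3,5-dihydroxyheptan-2-yl N,N-diisopropylcarbamate | COc1cc(CC[C@H](O)C[C@H](O)[C@@H](OC(=O)N(C(C)C)C(C)C)Cc2ccc(O[Si](C)(C)C(C)(C)C)cc2)ccc1O[Si](C)(C)C(C)(C)C | intermediate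
13 | (2S,3S,5S)-1-[4-(tert-butyldimethylsilyloxy)phenyl]-7-[4-(tert-butyldimethylsilyloxy)-3-methoxyphenyl]heptane-2,3,5-triol (formed in the flask) | COc1cc(CC[C@H](O)C[C@H](O)[C@@H](O)Cc2ccc(O[Si](C)(C)C(C)(C)C)cc2)ccc1O[Si](C)(C)C(C)(C)C | intermediate
14 | (2S,3S,5S)-1-(4-hydroxyphenyl)-7-(4-hydroxy-3-methoxyphenyl)heptane-2,3,5-triol | COc1cc(CC[C@H](O)C[C@H](O)[C@@H](O)Cc2ccc(O)cc2)ccc1O | target

**Step count:** 8 steps in total. Longest linear sequence: 6 steps (1, 2, 3, 6, 7, 8); the tyrosol branch (4, 5) joins at step 6.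

**Three steps most likely to fail, each with one fallback**

Step 6 (union of 9 with the lactone). The risks are over-addition of 9 to the liberated ketone and proton transfer from the C2–H of the product, which would lower yield and er. The fallback sets out from 4: MeNH(OMe)·HCl/Me2AlCl opens the lactone to the Weinreb amide (S)-3-hydroxy-N-methoxy-N-methyl-5-[4-(tert-butyldimethylsilyloxy)-3-methoxyphenyl]pentanamide F1. Its hydroxyl is deprotonated in the flask with iPrMgCl (1 equiv) and the solution is added to 9 at −78 °C. The N-methoxy-N-methyl tetrahedral chelate survives until the acidic quench, so the ketone is never exposed to the organolithium, and the sequence comes back to the route at 10.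

Step 3 (catalytic asymmetric [2+2]). The risk is low ee or conversion with this electron-rich, silyl-protected aldehyde. The fallback sets out from 3: Brown allylation with (+)-Ipc2B(allyl) (Et2O, −78 °C; NaOH/H2O2) gives (S)-1-[4-(tert-butyldimethylsilyloxy)-3-methoxyphenyl]hex-5-en-3-ol F2. Ozonolysis to a Sudan III end point with Me2S work-up, then Pinnick oxidation, gives (S)-3-hydroxy-5-[4-(tert-butyldimethylsilyloxy)-3-methoxyphenyl]pentanoic acid F3. PhSO2Cl/pyridine at 0 °C closes the β-lactone by carboxyl activation, with retention at the C–O stereocentre, and the route is rejoined at 4.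

Step 7 (1,3-syn reduction). The risk is that the α′-carbamate disturbs the boron chelate and lowers the dr. The fallback sets out from 10 and switches from 1,3-chelation control to 1,2-Felkin control: TESCl/imidazole gives the silyl ether (2S,5S)-1-[4-(tert-butyldimethylsilyloxy)phenyl]-7-[4-(tert-butyldimethylsilyloxy)-3-methoxyphenyl]-3-oxo-5-(triethylsilyloxy)heptan-2-yl N,N-diisopropylcarbamate F4. L-Selectride (THF, −78 °C) then reduces it with the C–OCb bond antiperiplanar to the hydride, giving the 2,3-syn alcohol (2S,3S,5S)-1-[4-(tert-butyldimethylsilyloxy)phenyl]-7-[4-(tert-butyldimethylsilyloxy)-3-methoxyphenyl]-3-hydroxy-5-(triethylsilyloxy)heptan-2-yl N,N-diisopropylcarbamate F5. PPTS/MeOH removes the triethylsilyl group while the aryl silyl ethers survive, and the route is rejoined at 12.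

**Further compounds**
F1 | step 6 | (S)-3-hydroxy-N-methoxy-N-methyl-5-[4-(tert-butyldimethylsilyloxy)-3-methoxyphenyl]pentanamide | COc1cc(CC[C@H](O)CC(=O)N(C)OC)ccc1O[Si](C)(C)C(C)(C)C
F2 | step 3 | (S)-1-[4-(tert-butyldimethylsilyloxy)-3-methoxyphenyl]hex-5-en-3-ol | COc1cc(CC[C@H](O)CC=C)ccc1O[Si](C)(C)C(C)(C)C
F3 | step 3 | (S)-3-hydroxy-5-[4-(tert-butyldimethylsilyloxy)-3-methoxyphenyl]pentanoic acid | COc1cc(CC[C@H](O)CC(=O)O)ccc1O[Si](C)(C)C(C)(C)C
F4 | step 7 | (2S,5S)-1-[4-(tert-butyldimethylsilyloxy)phenyl]-7-[4-(tert-butyldimethylsilyloxy)-3-methoxyphenyl]-3-oxo-5-(triethylsilyloxy)heptan-2-yl N,N-diisopropylcarbamate | COc1cc(CC[C@H](O[Si](CC)(CC)CC)CC(=O)[C@@H](OC(=O)N(C(C)C)C(C)C)Cc2ccc(O[Si](C)(C)C(C)(C)C)cc2)ccc1O[Si](C)(C)C(C)(C)C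
F5 | step 7 | (2S,3S,5S)-1-[4-(tert-butyldimethylsilyloxy)phenyl]-7-[4-(tert-butyldimethylsilyloxy)-3-methoxyphenyl]-3-hydroxy-5-(triethylsilyloxy)heptan-2-yl N,N-diisopropylcarbamate | COc1cc(CC[C@H](O[Si](CC)(CC)CC)C[C@H](O)[C@@H](OC(=O)N(C(C)C)C(C)C)Cc2ccc(O[Si](C)(C)C(C)(C)C)cc2)ccc1O[Si](C)(C)C(C)(C)C
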